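Take a ratio first: at 28 h the larch run leads the elm run by 0.151 M of c(target), against the 0.200 M of extra target it was charged with, so 0.755 of that surplus remains. Both flasks have the same charge of starting material and free catalyst, and their gains over the first 3.5 h read 0.0390 M and 0.039 M. I therefore take the target made in each as equal, and the shrinking surplus as target being lost. The logarithm of surplus charged over surplus left, divided by the time, reads 0.0100 h⁻¹: the target's loss constant, a first-order rate constant.

| flask | starting material | free catalyst | target | time |
|---|---|---|---|---|
| elm | 0.400 M | 0.0400 M |  |  |
| cedar | 0.800 M | 0.0400 M |  |  |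
| oak | 0.400 M | 0.0800 M |  |  |
| larch | 0.400 M | 0.0400 M | 0.200 M |  |
| birch | 0.400 M | 0.0400 M |  | 70 h |

- elm run (time / h: [target] / M): 3.5: 0.039; 7.0: 0.085; 10: 0.111; 14: 0.125; 18: 0.135; 21: 0.149; 24: 0.140; 28: 0.156
- cedar run (time / h: [target] / M): 3.5: 0.101; 7.0: 0.177; 10: 0.208; 14: 0.247; 18: 0.270; 21: 0.295; 24: 0.302; 28: 0.325
- oak run (time / h: [target] / M): 3.5: 0.083; 7.0: 0.117; 10: 0.140; 14: 0.171; 18: 0.174; 21: 0.195; 24: 0.188; 28: 0.206
- larch run (time / h: [target] / M): 3.5: 0.239; 7.0: 0.267; 10: 0.287; 14: 0.295; 18: 0.304; 21: 0.298; 24: 0.307; 28: 0.307

(scatter of a reading: 0.006 M)

* order of the initial rate in [free catalyst], near the charge of the elm run, the rate being that where two percent of its starting material are target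
* order of the initial rate in [starting material], near the charge of the elm run, the rate being that where two percent of its starting material are target (one fixed amount of target, the same in the runs compared)
* target in the birch run at 70 h, as a share of the starting material charged

- Overall: starting material -> target, with free catalyst as catalyst.
- Constant volume, constant temperature.
- An order is taken over about fifteen percent of the charge, up and down.

Here is my own reckoning for birch, which is elm's charge carried to 70 h. Replace elm's curve by its mean over a stretch. From 14 h to 28 h, one doubling of time, c(target) rose 0.0310 M around a mean of 0.141 M, so it lost 0.0197 M and made 0.0507 M. I assume each doubling makes that much. The way to 70 h is 1.32 doublings, giving 0.0671 M made, while a mean held at 0.156 M loses 0.0658 M, nearly the same. That ends at 0.157 M, or 39.3% of the charge. The error of the mean is small, since that end differs from the start by less than the scatter.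

Your forecast gives 1.05 and 1.2 for the orders and 49% for birch, reading larch's stall as “a reversible ceiling” and running elm's late drift on at 0.03 M per time doubling. Your birch number stands higher than mine.

    2 free catalyst ⇌ catalyst dimer, settled at all times (27.10 M⁻¹)
    free catalyst + starting material → target + free catalyst (2.131 M⁻¹ h⁻¹)
    2 free catalyst → 2 spent catalyst (4.104 M⁻¹ h⁻¹)
    target → decomposed product (0.01210 h⁻¹)

The flask gives 34.8% for birch, which is 0.139 M of target, with orders of 0.68 in free catalyst and 1.1 in starting material. The oak run's rate stood at 1.6 times the elm run's where the same amount had been made. Now put the loss constant, a reading from larch and elm with their scatter, on birch again: between elm's 0.156 M at 28 h and birch's 0.139 M at 70 h the mean is 0.148 M, so this estimate puts the target lost at about 0.0622 M. Against a net fall of 0.0167 M, the same estimate puts the target made in those hours at about 0.0455 M.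

Readings and results were generated by integration on assumed constants; the scatter is artificial.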